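By the time you read this you will want your quick number, so here are the flasks and your questions first.

| setting | spring | winter |
|---|---|---|
| G | 0.25 M | 0.25 M |
| L | 0.175 M | 0.175 M |
| Z | 0.500 M | 0.750 M |
| time | 6.0 h | 6.0 h |

    G + L ⇌ G.L (K1 = 16 /M, k1 = 0.0017 /M/s)
    Z + L → Z.L (k2 = 2.9 × 10⁻⁴ /M/s)
    G + Z → G.Z (k3 = 4.7 × 10⁻⁴ /M/s)
    2 Z → Z2 (k4 = 6.9 × 10⁻⁵ /M/s)

- two of one species on the left: rate k times its square, two consumed each time
- run time (spring): 6.0 h

- which of the two there is more of at the end, spring (G.L / G.Z)
- which of the two there is more of at the end, winter (G.L / G.Z)
- how much G.L is there at the end, in percent of the G charged: spring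
- how much G.L is there at the end, in percent of the G charged: winter

I count in fractions of the G charge: L stands at 0.700, and Z at 2.00 in spring and 3.00 in winter.

1. Free G meets a fork: L takes it at k1[L], Z at k3[Z]. At the charges, the part that Z takes is 0.441 in spring and 0.542 in winter; I call it the escape share.

2. The remainder is my first split into G.L: 55.9% in spring and 45.8% in winter. Both are smaller than the L charge allows.

3. But G.L falls back, with a mean life τ = K1/k1 of 2.61 h, shorter than the run. Each G freed meets the fork again, and the escape share of it leaves for G.Z. Holding that share fixed gives a pseudo-first-order leak, which integrates to: G.L = first split × exp(−share × t/τ).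

4. So I commit to 20.3% of G.L in spring and 13.2% in winter, with G.Z ahead in both. That is as far as it goes, for the reckoning holds Z and L at their charges.

Your forecast said G.Z in spring and G.Z in winter, with G.L at 16.5% and 10%, lower than mine, from “a rough mental march through the kinetics”.

The flask gives G.Z in spring, 67.7% against 16.7% of G.L, and G.Z in winter, 79.0% against 10.7%. My reckoning stands higher than the flask by 3.6 percentage points in spring and 2.5 points in winter.

Because G.L falls back to G + L, spring ends with 16.7% of G.L and not the 42.3% of the run without that step, the strongest single effect of the three tried on spring. That run has no leak, yet it stands lower than the 55.9% of my first split in spring. So my first split reads high.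

Take the winter flask with 0.70 M of L: the escape share is 0.229, which gives 45.7% of G.L. The computed flask holds 45.4%.

Its constants are invented; the flask was simulated.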